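**Retrosynthetic overview**
1. Key disconnection: the allylic ester C–O bond, giving linoleic acid 2 and an all-E C20 polyprenol. The bond is made first, on commercial geranylgeraniol 1, by DCC/DMAP acylation.
2. This ester is kept as the control element for the rest of the route: it deactivates the 2,3-olefin and suppresses allylic ionization, so no protecting group is needed.
3. Ring disconnection: the C10–C15 bond of geranylgeranyl linoleate 4 (geranylgeranyl numbering), closed by a catalytic asymmetric proton-initiated monocyclization ended by loss of H-12. This step sets the only stereocenter.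
4. Ring order: there is one ring, formed in the last step. The four acyclic olefin geometries (2E,6E and 9Z,12Z) come in with 1 and 2.

Assumption: the sense of induction of step 2 cannot be predicted, so the (S,S)-catalyst is written and its mirror image is used if a test run (chiral HPLC against a reference sample) gives the (R)-product.

**Step 1**
Reactants: 1 (2E,6E,10E)-geranylgeraniol; 2 linoleic acid
Product: 4 (2E,6E,10E)-geranylgeranyl linoleate, via O-acylisourea 3 (not isolated)
Conditions: DCC (1.2 equiv), DMAP (0.1 equiv), CH2Cl2, 0 °C to rt, Ar, dark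
Reagents that add atoms: none
Why: Steglich esterification: DCC turns 2 into O-acylisourea 3 and DMAP relays the acyl group to the unhindered primary allylic alcohol of 1 under neutral conditions, so neither the all-E polyene nor the skipped Z,Z-diene isomerizes and no stereocenter is involved.

**Step 2**
Reactants: 4 (2E,6E,10E)-geranylgeranyl linoleate
Product: 6 (2E,6E)-3,7-dimethyl-9-[(1S)-2,6,6-trimethylcyclohex-2-en-1-yl]nona-2,6-dien-1-yl linoleate (target), via cyclohexyl cation 5 (not isolated)
Conditions: (S,S)-IDPi Brønsted acid (5 mol%; N,N′-bis(trifluoromethylsulfonyl) imidodiphosphorimidate from two (S)-3,3′-bis(9,9-dimethylfluoren-2-yl)-BINOL units), CHCl3/(CF3)3COH 9:1, −40 °C, Ar, dark, to about 70% conversion; Et3N quench; AgNO3–silica chromatography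
Reagents that add atoms: none
Why: Proposed new method: catalytic asymmetric proton-initiated monocyclization (a formal ene-type cycloisomerization) in which the confined strong chiral acid protonates only the unhindered, most electron-rich terminal isopropylidene at C14 while the 10,11-olefin attacks C15 through a chair transition state held in the chiral pocket, which fixes the face of C10 and so the (S) center; in the low-polarity medium the tertiary C11 cation 5 is a contact ion pair whose basic IDPi anion removes the adjacent axial H-12 (giving the endocyclic ring olefin) faster than the rest of the chain, which lies outside the pocket, can fold for a second ring closure; the 2,3-olefin is switched off by the allylic ester, the cis-disubstituted linoleate olefins are too weakly basic to be protonated, and the hindered ring olefin of 6 is not re-protonated at partial conversion; the closest known reaction type is the IDPi-catalysed enantioselective proton-initiated polyene cyclization (hydroxyl-terminated) and olefin hydrofunctionalization, together with the stepwise acid cyclization of polyprenyl acetates that passes through monocyclic olefins.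

**Compound list**
1 | (2E,6E,10E)-geranylgeraniol, (2E,6E,10E)-3,7,11,15-tetramethylhexadeca-2,6,10,14-tetraen-1-ol | `OC/C=C(\C)CC/C=C(\C)CC/C=C(\C)CCC=C(C)C` | starting material
2 | linoleic acid, (9Z,12Z)-octadeca-9,12-dienoic acid | `CCCCC/C=C\C/C=C\CCCCCCCC(=O)O` | starting material
3 | O-acylisourea, O-linoleoyl-N,N′-dicyclohexylisourea | `CCCCC/C=C\C/C=C\CCCCCCCC(=O)OC(=NC1CCCCC1)NC1CCCCC1` | intermediate (not isolated)
4 | (2E,6E,10E)-geranylgeranyl linoleate, (2E,6E,10E)-3,7,11,15-tetramethylhexadeca-2,6,10,14-tetraen-1-yl (9Z,12Z)-octadeca-9,12-dienoate | `CCCCC/C=C\C/C=C\CCCCCCCC(=O)OC/C=C(\C)CC/C=C(\C)CC/C=C(\C)CCC=C(C)C` | intermediate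
5 | cyclohexyl cation, tertiary 2-cation of the 2,6,6-trimethylcyclohexyl ring, ring stereocenter as in 6, ion-paired with the catalyst anion | `CCCCC/C=C\C/C=C\CCCCCCCC(=O)OC/C=C(\C)CC/C=C(\C)CC[C@@H]1[C+](C)CCCC1(C)C` | intermediate (not isolated)
6 | (2E,6E)-3,7-dimethyl-9-[(1S)-2,6,6-trimethylcyclohex-2-en-1-yl]nona-2,6-dien-1-yl (9Z,12Z)-octadeca-9,12-dienoate | `CCCCC/C=C\C/C=C\CCCCCCCC(=O)OC/C=C(\C)CC/C=C(\C)CC[C@@H]1C(C)=CCCC1(C)C` | target

**Step count and risk**
Total step count: 2. Longest linear sequence: 2 (1 → 4 → 6). The route has only two steps, so both are ranked below and there is no third step to list.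

Risk 1, step 2 (the proposed new step). It can fail in four ways:
- cyclization runs on to bicyclic or tricyclic esters, or starts at an inner olefin;
- ee is low, or the exocyclic or tetrasubstituted ring-olefin isomers form (the latter destroys the stereocenter);
- the allylic ester ionizes;
- the cation takes a hydride from the bis-allylic CH2 of the linoleate.

It is followed by 1H NMR (ring vinyl H against isopropylidene methyls) and by chiral HPLC of the alcohol released from an aliquot with K2CO3/MeOH.

Fallback (known chemistry; sets out from linoleic acid 2 and comes back at target 6, leaving ester 4 aside). The ring and its stereocenter are made on a C10 piece and joined to a C10 chain by sulfone alkylation. Commercial geranic acid is cyclized with 85% H3PO4 to racemic α-cyclogeranic acid F1. F1 is resolved by crystallizing its 1-phenylethylammonium salt to (S)-α-cyclogeranic acid F2; the amine antipode is chosen so that the salt of the (S)-acid is the less soluble one, and ee is checked by chiral GC of the methyl ester. LiAlH4 in THF gives (S)-α-cyclogeraniol F3. PhSSPh/n-Bu3P converts F3 into (S)-α-cyclogeranyl phenyl sulfide F4, and H2O2 with catalytic (NH4)6Mo7O24 oxidizes F4 to (S)-α-cyclogeranyl phenyl sulfone F5. Separately, commercial geraniol is benzylated (NaH, BnBr) to geranyl benzyl ether F6. F6 is oxidized at the E-methyl group with catalytic SeO2/t-BuOOH to (2E,6E)-8-benzyloxy-2,6-dimethylocta-2,6-dien-1-ol F7, which CBr4/PPh3 converts into benzyl (2E,6E)-8-bromo-3,7-dimethylocta-2,6-dien-1-yl ether F8. The lithio derivative of F5 (n-BuLi, THF, −78 °C) is alkylated by F8 to the C20 benzyl ether sulfone F9 (both epimers at the sulfonyl carbon are used). Li in EtNH2 at −78 °C removes the phenylsulfonyl and benzyl groups in one operation to give (2E,6E)-3,7-dimethyl-9-[(1S)-2,6,6-trimethylcyclohex-2-en-1-yl]nona-2,6-dien-1-ol F10. F10 is esterified with 2 under the conditions of step 1 to give 6. F10 also serves as the reference sample for the configuration check of step 2.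

Risk 2, step 1. It can fail through N-acylurea formation from 3, incomplete conversion, or air oxidation of the skipped diene during work-up.

Fallback (sets out from 1 and 2 and comes back at 4). The alcohol is activated instead of the acid: Mitsunobu esterification (PPh3, diisopropyl azodicarboxylate, THF, 0 °C) lets the linoleate anion displace the activated primary allylic oxygen of 1 by SN2 to give 4 directly. This fallback makes no new compound (none F0).

**Further compounds**
F0 | step 1 | none | none
F1 | step 2 | racemic α-cyclogeranic acid, 2,6,6-trimethylcyclohex-2-ene-1-carboxylic acid | `CC1=CCCC(C)(C)C1C(=O)O`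
F2 | step 2 | (S)-α-cyclogeranic acid, (1S)-2,6,6-trimethylcyclohex-2-ene-1-carboxylic acid | `OC(=O)[C@@H]1C(C)=CCCC1(C)C`
F3 | step 2 | (S)-α-cyclogeraniol, [(1S)-2,6,6-trimethylcyclohex-2-en-1-yl]methanol | `OC[C@@H]1C(C)=CCCC1(C)C`
F4 | step 2 | (S)-α-cyclogeranyl phenyl sulfide | `c1ccccc1SC[C@@H]1C(C)=CCCC1(C)C`
F5 | step 2 | (S)-α-cyclogeranyl phenyl sulfone | `O=S(=O)(C[C@@H]1C(C)=CCCC1(C)C)c1ccccc1`
F6 | step 2 | geranyl benzyl ether, benzyl (2E)-3,7-dimethylocta-2,6-dien-1-yl ether | `CC(C)=CCC/C(C)=C/COCc1ccccc1`
F7 | step 2 | (2E,6E)-8-benzyloxy-2,6-dimethylocta-2,6-dien-1-ol | `OC/C(C)=C/CC/C(C)=C/COCc1ccccc1`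
F8 | step 2 | benzyl (2E,6E)-8-bromo-3,7-dimethylocta-2,6-dien-1-yl ether | `BrC/C(C)=C/CC/C(C)=C/COCc1ccccc1`
F9 | step 2 | C20 benzyl ether sulfone, benzyl (2E,6E)-3,7-dimethyl-9-phenylsulfonyl-9-[(1S)-2,6,6-trimethylcyclohex-2-en-1-yl]nona-2,6-dien-1-yl ether, epimers at C9 | `O=S(=O)(c1ccccc1)C(C/C(C)=C/CC/C(C)=C/COCc1ccccc1)[C@@H]1C(C)=CCCC1(C)C`
F10 | step 2 | (2E,6E)-3,7-dimethyl-9-[(1S)-2,6,6-trimethylcyclohex-2-en-1-yl]nona-2,6-dien-1-ol | `OC/C=C(\C)CC/C=C(\C)CC[C@@H]1C(C)=CCCC1(C)C`
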